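## Analysis of the target

The target 21 is a flavanone. Ring C (O1, C2, C3, C4, C4a, C8a) is a chroman-4-one fused to ring A, which carries O1 at C8a, a prenyl group at C8, a free hydroxyl at C7, a second prenyl group at C6 and one hydrogen at C5; ring B is a plain phenyl on C2. The only stereocenter is C2, of S configuration, a benzylic ether carbon β to the C4 ketone. It has no stereochemical partner but is labile: base or acid can open ring C by retro-oxa-Michael reaction to the achiral 2'-hydroxychalcone, and reclosure gives the racemate. The two trisubstituted alkenes each sit ortho to a phenolic oxygen, so Brønsted or Lewis acids can close them onto O1 or the C7 oxygen as 2,2-dimethylchromans; they also rule out hydrogenolysis and electrophilic oxidants. The difficulty is therefore twofold: the C4 acyl carbon must be attached to C4a of a fully loaded, acid-sensitive ring A without Friedel–Crafts or Lewis-acid Fries conditions, and C2 must be set as S and kept through the deprotections. The structural feature used is that, of the three ring A carbons ortho or para to O1 (C8, C4a and C6), only C4a bears hydrogen; C8 and C6 are blocked by the prenyl groups. An acyl group released from O1 can therefore be retained at one carbon only, so the whole C4–C3–C2 chain, with C2 preformed as an (R)-silyloxy carbon, can be placed on O1 as an ester and moved to C4a with light.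

## Retrosynthetic reasoning

Positions are given in flavanone numbering for all intermediates.

21 to 20. The last cut is the O–Si bond at the C7 oxygen. A silyl ether is chosen for this oxygen because buffered desilylation avoids both the acid that would cyclize the flanking prenyl groups and the free base that would open ring C.

20 to 19. The O1–C2 bond is cut. This bond carries the stereocenter, and cutting it exposes a phenol and a secondary benzylic alcohol, which a Mitsunobu etherification joins again by 6-exo-tet displacement with inversion. Compound 19 must therefore be R at the carbinol. Cutting C2–C3 or C2–phenyl would call for a new asymmetric induction, and closing the ring by conjugate addition would give the racemate. The gain is that the stereocenter becomes that of a commercial β-hydroxy ester.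

19 to 18. The carbinol oxygen carries a triethylsilyl group in 18. It masks the alcohol during ester formation and irradiation and is removed by mild acid-catalysed solvolysis that leaves the aryl silyl ether of the C7 oxygen in place.

18 to 16. The C4–C4a bond is cut and the acyl group is returned to O1, giving the aryl ester 16. The forward reaction is a photochemical 1,3-acyl shift from oxygen to carbon. The cut is made here because C4a is the only open position ortho or para to O1, so the regiochemistry is a consequence of the substitution pattern, and because the reaction needs no acid. The forward step must break the O1–acyl bond and form the C4–C4a bond without touching the prenyl groups, the silyl ethers or the (R) centre.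

16 to 15, and 15 to 10 plus 14. The C7 O–Si bond and the O1–acyl bond are cut in turn. The two hydroxyls of the diol 10 differ in their surroundings: the one that becomes O1 has one prenyl and one hydrogen as ortho neighbours, while the one that becomes the C7 oxygen lies between both prenyl groups. Acylation with acid 14 is therefore placed first, on the more accessible hydroxyl, and a forcing silylation of the hindered hydroxyl second.

14 to 12 to 11. The acid comes from the commercial (R)-hydroxy ester 11 by silylation and saponification; the stereocenter is not touched.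

10 to 9 to 6 to 2 to 1, with 3. Both aryl–CH2 bonds are cut to prenyl bromide 3 and an aryl metal. The methoxymethyl ethers of 2 protect the phenols and direct the metalations. The first prenyl group is attached at the carbon that carries bromine in 1, by bromine–lithium exchange, so its site is unambiguous. The second goes to the carbon between the two acetal oxygens of 6, the position that both groups direct to. The opposite order is avoided: a prenyl group placed first between the two acetal oxygens would have its benzylic, allylic CH2 flanked by both directing groups, and lateral deprotonation would compete with the second ring metalation.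

## Alternatives that were turned down

Alternative 1: Ring A is taken apart into a vinylketene and an ynol ether, cutting C7–C8, C6–C7 and C4a–C8a.
- Forward key step: irradiation of (E)-1-diazo-7-methylocta-3,6-dien-2-one A2 triggers a Wolff rearrangement to a vinylketene. This adds to triisopropyl[(5-methylhex-4-en-1-yn-1-yl)oxy]silane A3 by [2+2] cycloaddition, and 4π opening, 6π closure and tautomerization give 2,6-bis(3-methylbut-2-enyl)-3-(triisopropylsilyloxy)phenol A1.
- For it: the positions of both prenyl groups and both oxygens follow from connectivity, the two oxygens are differentiated as soon as the ring forms, and the conditions are neutral.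
- Against it: it constructs a benzene ring that 1 already supplies. A2 and A3 each need several steps, and the skipped diene of A2 is prone to move into conjugation. Carbene and ketene intermediates must ignore two trisubstituted alkenes. A1 carries its free hydroxyl at C7 and its silyl group on O1, the reverse of what acylation at O1 needs, so a protecting-group exchange would follow.
- Comparison: A1 is only at the level of the diol 10; the C4–C4a bond, the O1–C2 bond and the stereocenter all remain to be made. On regiocontrol it is stronger than the chosen route, which relies on directed metalation and on a selective acylation. The chosen route reaches 10 in four steps from a bought ring and spends its one risky step on the bond that the benzannulation leaves unsolved.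

Alternative 2: The C2–C3 bond is cut.
- Forward key step: 1-[2-(benzyloxy)-4-(methoxymethoxy)-3,5-bis(3-methylbut-2-enyl)phenyl]-2-diazoethan-1-one A5 is decomposed by a chiral dirhodium tetracarboxylate (divalent rhodium). The carbene at C3 inserts into one of the two enantiotopic benzylic C–H bonds of the O1 benzyl ether, closing ring C and giving (S)-7-(methoxymethoxy)-6,8-bis(3-methylbut-2-enyl)flavanone A4.
- For it: ring C and the C2 stereocenter arise in one catalytic operation, the C–H bond is activated by the adjacent oxygen, and no chalcone-type intermediate is involved.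
- Against it: the six-membered insertion must compete with attack of the carbene on the O1 lone pair, which leads through an oxonium ylide and benzyl shift to a ring-contracted five-membered ketone. It must also compete with addition to the benzyl phenyl ring and to the prenyl alkenes. Discrimination between two hydrogens of a freely rotating benzyl group by an acceptor-only carbene is usually modest. A5 needs a carboxyl carbon at C4a, so the C4–C4a bond still has to be made by other means. The methoxymethyl group of A4 must finally leave under acid between two prenyl groups.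
- Comparison: it is stronger on convergence and on catalytic asymmetric induction. The chosen route instead takes its configuration from a commercial ester of secured enantiopurity and has a key step with one structurally allowed outcome.

Alternative 3: The C2–phenyl bond is cut.
- Forward key step: 7-(tert-butyldimethylsilyloxy)-6,8-bis(3-methylbut-2-enyl)chromen-4-one A7 takes up a phenyl group from a phenylboron reagent in a 1,4-addition catalysed by a hydroxorhodium complex (monovalent rhodium) with a chiral bisphosphine. The product is (S)-7-(tert-butyldimethylsilyloxy)-6,8-bis(3-methylbut-2-enyl)flavanone A6, the same substance as 20 of the chosen route.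
- For it: asymmetric arylation of chromones is an established reaction type. The stereocenter is set by a catalyst in the last carbon–carbon bond formation, ring B can be varied late, and the route meets the chosen one at its penultimate compound without activating a β-hydroxy ketone. On this last point it is stronger than the chosen route, whose Mitsunobu closure risks elimination.
- Against it: the chromone is a vinylogous ester made still less electrophilic by the C7 oxygen donor. The aqueous, basic medium of transmetalation can open the product ring or cleave the aryl silyl ether. A7 itself requires a 2-hydroxyaryl methyl ketone at C4a, so the C4–C4a bond must be made anyway, followed by enaminone formation and ring closure.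
- Comparison: the chosen route makes the aryl ketone and delivers the complete C4–C3–C2 chain with its stereocenter in the same step, and its enantiopurity does not depend on a catalyst working on a deactivated acceptor.

Key step: step 9

## Route

Remark: 1, 3 and 11 are taken as commercial; prenyl means 3-methylbut-2-enyl, MOM methoxymethyl, TES triethylsilyl, TBS tert-butyldimethylsilyl.

Step 1
Reactants: 1 4-bromobenzene-1,3-diol (4-bromoresorcinol)
Product: 2 1-bromo-2,4-bis(methoxymethoxy)benzene
Conditions: MOMCl (2.5 equiv), iPr2NEt (3 equiv), CH2Cl2, 0 °C to rt
Reagents that add atoms: chloromethyl methyl ether (MOMCl), COCCl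
Why: Williamson-type O-alkylation of both phenols by the reactive chloromethyl ether under amine base; the acetal ethers serve as protecting and metal-directing groups in the next two steps.

Step 2
Reactants: 2 1-bromo-2,4-bis(methoxymethoxy)benzene; 3 1-bromo-3-methylbut-2-ene (prenyl bromide)
Product: 6 2,4-bis(methoxymethoxy)-1-(3-methylbut-2-enyl)benzene, via aryllithium 4 (not isolated), via arylcopper 5 (not isolated)
Conditions: n-BuLi, THF, −78 °C; CuBr·SMe2 (1 equiv), −78 to −40 °C; then 3, −78 °C to rt
Reagents that add atoms: none
Why: Bromine–lithium exchange at −78 °C is faster than any deprotonation and fixes the metal at the former C–Br carbon (the future C6). Transmetalation to copper and allylic substitution at the unhindered CH2 terminus of 3 then give the linear prenyl arene.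

Step 3
Reactants: 6 2,4-bis(methoxymethoxy)-1-(3-methylbut-2-enyl)benzene; 3 1-bromo-3-methylbut-2-ene
Product: 9 1,3-bis(methoxymethoxy)-2,4-bis(3-methylbut-2-enyl)benzene, via aryllithium 7 (not isolated), via arylcopper 8 (not isolated)
Conditions: n-BuLi (1.2 equiv), THF, 0 °C to rt; CuBr·SMe2 (1 equiv), −40 °C; then 3, −40 °C to rt
Reagents that add atoms: none
Why: Directed ortho-metalation at the ring carbon between the two acetal oxygens (the future C8), the site both groups direct to. The existing prenyl CH2 has only one directing neighbour, so ring lithiation should dominate. Copper-mediated allylation follows as in step 2.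

Step 4
Reactants: 9 1,3-bis(methoxymethoxy)-2,4-bis(3-methylbut-2-enyl)benzene
Product: 10 2,4-bis(3-methylbut-2-enyl)benzene-1,3-diol
Conditions: HCl (3 M aq., 1 equiv), MeOH, rt, stopped at full conversion
Reagents that add atoms: none
Why: Acid-catalysed acetal exchange with methanol. Aryl methoxymethyl ethers cleave under dilute acid at room temperature, below the acidity and temperature needed to protonate a trisubstituted alkene and close a chroman.

Step 5
Reactants: 11 ethyl (R)-3-hydroxy-3-phenylpropanoate
Product: 12 ethyl (R)-3-phenyl-3-(triethylsilyloxy)propanoate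
Conditions: TESCl, imidazole, CH2Cl2, 0 °C to rt
Reagents that add atoms: chlorotriethylsilane (TESCl), CC[Si](Cl)(CC)CC
Why: Standard silylation of a secondary alcohol; the stereocenter is not involved.

Step 6
Reactants: 12 ethyl (R)-3-phenyl-3-(triethylsilyloxy)propanoate
Product: 14 (R)-3-phenyl-3-(triethylsilyloxy)propanoic acid, via lithium carboxylate 13 (not isolated)
Conditions: LiOH·H2O, THF/MeOH/H2O, 0 °C to rt; then cold 0.5 M HCl to pH 4
Reagents that add atoms: lithium hydroxide (its hydroxide supplies the new carboxyl oxygen), [Li+].[OH-]
Why: Ester saponification; the stereocenter is β to the carboxyl and cannot epimerize by enolization. Low temperature and acidification only to pH 4 keep β-elimination and loss of the triethylsilyl group in check.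

Step 7
Reactants: 10 2,4-bis(3-methylbut-2-enyl)benzene-1,3-diol; 14 (R)-3-phenyl-3-(triethylsilyloxy)propanoic acid
Product: 15 3-hydroxy-2,4-bis(3-methylbut-2-enyl)phenyl (R)-3-phenyl-3-(triethylsilyloxy)propanoate
Conditions: DCC, DMAP (cat.), CH2Cl2, 0 °C to rt, 10 in slight excess
Reagents that add atoms: none
Why: Steglich esterification. The acylpyridinium intermediate is bulky and should react at the hydroxyl with one ortho hydrogen (the future O1) in preference to the hydroxyl enclosed by two prenyl groups; excess diol suppresses double acylation.

Step 8
Reactants: 15 3-hydroxy-2,4-bis(3-methylbut-2-enyl)phenyl (R)-3-phenyl-3-(triethylsilyloxy)propanoate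
Product: 16 3-(tert-butyldimethylsilyloxy)-2,4-bis(3-methylbut-2-enyl)phenyl (R)-3-phenyl-3-(triethylsilyloxy)propanoate
Conditions: TBSOTf, 2,6-lutidine, CH2Cl2, −78 to 0 °C
Reagents that add atoms: tert-butyldimethylsilyl trifluoromethanesulfonate (TBSOTf), CC(C)(C)[Si](C)(C)OS(=O)(=O)C(F)(F)F
Why: The silyl triflate is reactive enough for a phenol with two ortho substituents, and the non-nucleophilic base leaves the aryl ester and the triethylsilyl ether untouched.

Step 9
Reactants: 16 3-(tert-butyldimethylsilyloxy)-2,4-bis(3-methylbut-2-enyl)phenyl (R)-3-phenyl-3-(triethylsilyloxy)propanoate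
Product: 18 (R)-1-[4-(tert-butyldimethylsilyloxy)-2-hydroxy-3,5-bis(3-methylbut-2-enyl)phenyl]-3-phenyl-3-(triethylsilyloxy)propan-1-one, via dienone 17 (not isolated)
Conditions: hν (254 nm, low-pressure Hg lamp, quartz), degassed cyclohexane (5 mM), argon, 20 °C, run to partial conversion with recovered 16 re-irradiated
Reagents that add atoms: none
Why: This is a photo-Fries rearrangement, the closest known reaction type being the light-induced 1,3-acyl shift of aryl alkanoates to ortho-hydroxyaryl ketones. Excitation of the aryl ester leads to homolysis of the O1–acyl bond and a singlet acyl/phenoxyl radical pair held in the solvent cage. The phenoxyl radical carries spin at O1, C8, C4a and C6; bonding of the acyl carbon to C4a gives dienone 17, whose C4a hydrogen moves to oxygen to give the hydrogen-bonded phenol 18. Bonding at the prenyl-bearing C8 or C6 gives dienones with no hydrogen to lose, which fall back to the radical pair, and bonding at O1 returns 16, so C4a is the only exit that is retained. No ring closes and no lasting stereocenter is formed: the sp3 carbon of 17 is erased on tautomerization, and the (R) centre lies two carbons from the acyl radical and is not touched. The step needs site selectivity, which the two prenyl blocks secure, and chemoselectivity against cyclization of an excited phenol onto a neighbouring prenyl group. The silyl group on the C7 oxygen secures the latter, together with the O1–H to C4 carbonyl hydrogen bond of 18, which drains the excited state by proton transfer. The medium is neutral, so the prenyl groups and both silyl ethers should survive, and a dilute, degassed, non-polar solution favours in-cage recombination over escape.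

Step 10
Reactants: 18 (R)-1-[4-(tert-butyldimethylsilyloxy)-2-hydroxy-3,5-bis(3-methylbut-2-enyl)phenyl]-3-phenyl-3-(triethylsilyloxy)propan-1-one
Product: 19 (R)-1-[4-(tert-butyldimethylsilyloxy)-2-hydroxy-3,5-bis(3-methylbut-2-enyl)phenyl]-3-hydroxy-3-phenylpropan-1-one
Conditions: PPTS (0.2 equiv), MeOH/CH2Cl2, 0 °C
Reagents that add atoms: none
Why: Acid-catalysed methanolysis of an alkyl triethylsilyl ether. The weak pyridinium acid cannot protonate the prenyl alkenes, and the hindered aryl tert-butyldimethylsilyl ether is stable to it.

Step 11
Reactants: 19 (R)-1-[4-(tert-butyldimethylsilyloxy)-2-hydroxy-3,5-bis(3-methylbut-2-enyl)phenyl]-3-hydroxy-3-phenylpropan-1-one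
Product: 20 (S)-7-(tert-butyldimethylsilyloxy)-6,8-bis(3-methylbut-2-enyl)-2-phenylchroman-4-one
Conditions: PPh3, DIAD, THF (0.02 M), 0 °C
Reagents that add atoms: none
Why: Intramolecular Mitsunobu etherification. The benzylic hydroxyl becomes an alkoxyphosphonium leaving group and is displaced from the rear by the O1 phenoxide in a 6-exo-tet closure, so the (R) carbinol gives the (S) ether at C2 by inversion. The phenol is acidified by its ortho carbonyl and is a competent pronucleophile; dilution and low temperature favour ring closure over elimination.

Step 12
Reactants: 20 (S)-7-(tert-butyldimethylsilyloxy)-6,8-bis(3-methylbut-2-enyl)-2-phenylchroman-4-one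
Product: 21 (S)-7-hydroxy-6,8-bis(3-methylbut-2-enyl)-2-phenylchroman-4-one (7-hydroxy-6,8-diprenylflavanone)
Conditions: TBAF, AcOH (1.2 equiv per fluoride), THF, 0 °C
Reagents that add atoms: none
Why: Fluoride cleaves the aryl silyl ether quickly. The acetic acid buffer protonates the phenoxide as it forms, so ring C is not opened and C2 keeps its configuration, and no acid strong enough to cyclize the prenyl groups is present.

## Compound list

1 | 4-bromobenzene-1,3-diol (4-bromoresorcinol) | Oc1ccc(Br)c(O)c1 | starting material
2 | 1-bromo-2,4-bis(methoxymethoxy)benzene | COCOc1ccc(Br)c(OCOC)c1 | intermediate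
3 | 1-bromo-3-methylbut-2-ene (prenyl bromide) | CC(C)=CCBr | starting material
4 | [2,4-bis(methoxymethoxy)phenyl]lithium | [Li]c1ccc(OCOC)cc1OCOC | intermediate (not isolated)
5 | [2,4-bis(methoxymethoxy)phenyl]copper | [Cu]c1ccc(OCOC)cc1OCOC | intermediate (not isolated)
6 | 2,4-bis(methoxymethoxy)-1-(3-methylbut-2-enyl)benzene | COCOc1ccc(CC=C(C)C)c(OCOC)c1 | intermediate
7 | [2,6-bis(methoxymethoxy)-3-(3-methylbut-2-enyl)phenyl]lithium | COCOc1ccc(CC=C(C)C)c(OCOC)c1[Li] | intermediate (not isolated)
8 | [2,6-bis(methoxymethoxy)-3-(3-methylbut-2-enyl)phenyl]copper | COCOc1ccc(CC=C(C)C)c(OCOC)c1[Cu] | intermediate (not isolated)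
9 | 1,3-bis(methoxymethoxy)-2,4-bis(3-methylbut-2-enyl)benzene | COCOc1ccc(CC=C(C)C)c(OCOC)c1CC=C(C)C | intermediate
10 | 2,4-bis(3-methylbut-2-enyl)benzene-1,3-diol | Oc1ccc(CC=C(C)C)c(O)c1CC=C(C)C | intermediate
11 | ethyl (R)-3-hydroxy-3-phenylpropanoate | CCOC(=O)C[C@@H](O)c1ccccc1 | starting material
12 | ethyl (R)-3-phenyl-3-(triethylsilyloxy)propanoate | CCOC(=O)C[C@@H](O[Si](CC)(CC)CC)c1ccccc1 | intermediate
13 | lithium (R)-3-phenyl-3-(triethylsilyloxy)propanoate | [Li+].[O-]C(=O)C[C@@H](O[Si](CC)(CC)CC)c1ccccc1 | intermediate (not isolated)
14 | (R)-3-phenyl-3-(triethylsilyloxy)propanoic acid | OC(=O)C[C@@H](O[Si](CC)(CC)CC)c1ccccc1 | intermediate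
15 | 3-hydroxy-2,4-bis(3-methylbut-2-enyl)phenyl (R)-3-phenyl-3-(triethylsilyloxy)propanoate | CC(C)=CCc1ccc(OC(=O)C[C@@H](O[Si](CC)(CC)CC)c2ccccc2)c(CC=C(C)C)c1O | intermediate
16 | 3-(tert-butyldimethylsilyloxy)-2,4-bis(3-methylbut-2-enyl)phenyl (R)-3-phenyl-3-(triethylsilyloxy)propanoate | CC(C)=CCc1ccc(OC(=O)C[C@@H](O[Si](CC)(CC)CC)c2ccccc2)c(CC=C(C)C)c1O[Si](C)(C)C(C)(C)C | intermediate
17 | 3-(tert-butyldimethylsilyloxy)-2,4-bis(3-methylbut-2-enyl)-6-[(R)-3-phenyl-3-(triethylsilyloxy)propanoyl]cyclohexa-2,4-dien-1-one (ring sp3 carbon unspecified) | O=C1C(CC=C(C)C)=C(O[Si](C)(C)C(C)(C)C)C(CC=C(C)C)=CC1C(=O)C[C@@H](O[Si](CC)(CC)CC)c1ccccc1 | intermediate (not isolated)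
18 | (R)-1-[4-(tert-butyldimethylsilyloxy)-2-hydroxy-3,5-bis(3-methylbut-2-enyl)phenyl]-3-phenyl-3-(triethylsilyloxy)propan-1-one | CC(C)=CCc1cc(C(=O)C[C@@H](O[Si](CC)(CC)CC)c2ccccc2)c(O)c(CC=C(C)C)c1O[Si](C)(C)C(C)(C)C | intermediate
19 | (R)-1-[4-(tert-butyldimethylsilyloxy)-2-hydroxy-3,5-bis(3-methylbut-2-enyl)phenyl]-3-hydroxy-3-phenylpropan-1-one | CC(C)=CCc1cc(C(=O)C[C@@H](O)c2ccccc2)c(O)c(CC=C(C)C)c1O[Si](C)(C)C(C)(C)C | intermediate
20 | (S)-7-(tert-butyldimethylsilyloxy)-6,8-bis(3-methylbut-2-enyl)-2-phenylchroman-4-one | CC(C)=CCc1cc2c(c(CC=C(C)C)c1O[Si](C)(C)C(C)(C)C)O[C@H](c1ccccc1)CC2=O | intermediate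
21 | (S)-7-hydroxy-6,8-bis(3-methylbut-2-enyl)-2-phenylchroman-4-one (7-hydroxy-6,8-diprenylflavanone) | CC(C)=CCc1cc2c(c(CC=C(C)C)c1O)O[C@H](c1ccccc1)CC2=O | target

## Step count and least certain steps

Total: 12 steps. Longest linear sequence: 10 steps (1 to 21 through steps 1, 2, 3, 4, 7, 8, 9, 10, 11, 12); the acid 14 is made in a 2-step side branch from 11.

Step 9 (key step).
- What may go wrong: the radicals may escape from the cage, with loss of the acyl group by decarbonylation or hydrogen transfer. Conversion may stall as the product absorbs the light. The aryl–CH2–alkene units may undergo excited-state reactions of their own.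
- Fallback by polar chemistry, setting out from 16 and returning at 18:
  - The aryl ester 16 is cleaved with the chloromagnesium amide of N,O-dimethylhydroxylamine (MeNHOMe·HCl, i-PrMgCl, THF, −20 °C). This gives both halves in usable form: 3-(tert-butyldimethylsilyloxy)-2,4-bis(3-methylbut-2-enyl)phenol F1 and (R)-N-methoxy-N-methyl-3-phenyl-3-(triethylsilyloxy)propanamide F2.
  - F1 is brominated at its only open ortho position (NBS, cat. i-Pr2NH, CH2Cl2, −78 °C) to 6-bromo-3-(tert-butyldimethylsilyloxy)-2,4-bis(3-methylbut-2-enyl)phenol F3.
  - F3 is converted with n-BuLi (2.2 equiv, THF, −78 °C) into the lithium phenoxide aryllithium, which adds to F2 and gives 18 on work-up.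

Step 11.
- What may go wrong: the activated benzylic oxygen is β to a ketone, so elimination to the enone can compete with displacement. Ionization at the benzylic carbon, or reclosure of the enone, would erode the enantiopurity.
- Fallback that gives up stereospecific closure for a resolution, setting out from 19 and returning at 20:
  - Dehydration of 19 (MsCl, Et3N, CH2Cl2, −20 °C to rt) gives (E)-1-[4-(tert-butyldimethylsilyloxy)-2-hydroxy-3,5-bis(3-methylbut-2-enyl)phenyl]-3-phenylprop-2-en-1-one F4.
  - Base-mediated oxa-Michael closure (NaOAc, EtOH, reflux) gives racemic 7-(tert-butyldimethylsilyloxy)-6,8-bis(3-methylbut-2-enyl)-2-phenylchroman-4-one F5.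
  - The enantiomers of F5 are separated by preparative chromatography on a chiral stationary phase; the S enantiomer is 20.

Step 4.
- What may go wrong: acid-promoted closure of a prenyl group onto a freed phenol, or addition of HCl or methanol across an alkene, before both acetals have left.
- Fallback that replaces the acid-labile directing group by a fluoride-labile one, setting out from 1 and returning at 10:
  - 1 is converted with 2-(trimethylsilyl)ethoxymethyl chloride and i-Pr2NEt into 1-bromo-2,4-bis{[2-(trimethylsilyl)ethoxy]methoxy}benzene F6.
  - The sequences of steps 2 and 3 give 2,4-bis{[2-(trimethylsilyl)ethoxy]methoxy}-1-(3-methylbut-2-enyl)benzene F7 and then 1,3-bis{[2-(trimethylsilyl)ethoxy]methoxy}-2,4-bis(3-methylbut-2-enyl)benzene F8.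
  - F8 is cleaved with TBAF in DMF at 60 °C, with ethylenediamine as formaldehyde scavenger, to give 10 without any acid.

Step 7.
- What may go wrong: insufficient discrimination between the two phenols, giving the regioisomeric ester or the diester.
- Fallback that moves the selection from acylation to desilylation, setting out from 10 and returning at 16:
  - Both phenols of 10 are silylated (TBSOTf, 2,6-lutidine) to 1,3-bis(tert-butyldimethylsilyloxy)-2,4-bis(3-methylbut-2-enyl)benzene F9.
  - The less shielded aryl silyl ether is removed (K2CO3, MeOH, 0 °C) to give 3-(tert-butyldimethylsilyloxy)-2,4-bis(3-methylbut-2-enyl)phenol F1.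
  - The single free hydroxyl of F1 is esterified with 14 (DCC, DMAP) to give 16.

## Further compounds

F1 | step 9 | 3-(tert-butyldimethylsilyloxy)-2,4-bis(3-methylbut-2-enyl)phenol | CC(C)=CCc1ccc(O)c(CC=C(C)C)c1O[Si](C)(C)C(C)(C)C
F2 | step 9 | (R)-N-methoxy-N-methyl-3-phenyl-3-(triethylsilyloxy)propanamide | CON(C)C(=O)C[C@@H](O[Si](CC)(CC)CC)c1ccccc1
F3 | step 9 | 6-bromo-3-(tert-butyldimethylsilyloxy)-2,4-bis(3-methylbut-2-enyl)phenol | CC(C)=CCc1cc(Br)c(O)c(CC=C(C)C)c1O[Si](C)(C)C(C)(C)C
F4 | step 11 | (E)-1-[4-(tert-butyldimethylsilyloxy)-2-hydroxy-3,5-bis(3-methylbut-2-enyl)phenyl]-3-phenylprop-2-en-1-one | CC(C)=CCc1cc(C(=O)/C=C/c2ccccc2)c(O)c(CC=C(C)C)c1O[Si](C)(C)C(C)(C)C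
F5 | step 11 | racemic 7-(tert-butyldimethylsilyloxy)-6,8-bis(3-methylbut-2-enyl)-2-phenylchroman-4-one | CC(C)=CCc1cc2c(c(CC=C(C)C)c1O[Si](C)(C)C(C)(C)C)OC(c1ccccc1)CC2=O
F6 | step 4 | 1-bromo-2,4-bis{[2-(trimethylsilyl)ethoxy]methoxy}benzene | C[Si](C)(C)CCOCOc1ccc(Br)c(OCOCC[Si](C)(C)C)c1
F7 | step 4 | 2,4-bis{[2-(trimethylsilyl)ethoxy]methoxy}-1-(3-methylbut-2-enyl)benzene | C[Si](C)(C)CCOCOc1ccc(CC=C(C)C)c(OCOCC[Si](C)(C)C)c1
F8 | step 4 | 1,3-bis{[2-(trimethylsilyl)ethoxy]methoxy}-2,4-bis(3-methylbut-2-enyl)benzene | C[Si](C)(C)CCOCOc1ccc(CC=C(C)C)c(OCOCC[Si](C)(C)C)c1CC=C(C)C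
F9 | step 7 | 1,3-bis(tert-butyldimethylsilyloxy)-2,4-bis(3-methylbut-2-enyl)benzene | CC(C)=CCc1ccc(O[Si](C)(C)C(C)(C)C)c(CC=C(C)C)c1O[Si](C)(C)C(C)(C)C
A1 | alternative 1 | 2,6-bis(3-methylbut-2-enyl)-3-(triisopropylsilyloxy)phenol | CC(C)=CCc1ccc(O[Si](C(C)C)(C(C)C)C(C)C)c(CC=C(C)C)c1O
A2 | alternative 1 | (E)-1-diazo-7-methylocta-3,6-dien-2-one | CC(C)=CC/C=C/C(=O)C=[N+]=[N-]
A3 | alternative 1 | triisopropyl[(5-methylhex-4-en-1-yn-1-yl)oxy]silane | CC(C)=CCC#CO[Si](C(C)C)(C(C)C)C(C)C
A4 | alternative 2 | (S)-7-(methoxymethoxy)-6,8-bis(3-methylbut-2-enyl)flavanone | CC(C)=CCc1cc2c(c(CC=C(C)C)c1OCOC)O[C@H](c1ccccc1)CC2=O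
A5 | alternative 2 | 1-[2-(benzyloxy)-4-(methoxymethoxy)-3,5-bis(3-methylbut-2-enyl)phenyl]-2-diazoethan-1-one | CC(C)=CCc1cc(C(=O)C=[N+]=[N-])c(OCc2ccccc2)c(CC=C(C)C)c1OCOC
A6 | alternative 3 | (S)-7-(tert-butyldimethylsilyloxy)-6,8-bis(3-methylbut-2-enyl)flavanone | CC(C)=CCc1cc2c(c(CC=C(C)C)c1O[Si](C)(C)C(C)(C)C)O[C@H](c1ccccc1)CC2=O
A7 | alternative 3 | 7-(tert-butyldimethylsilyloxy)-6,8-bis(3-methylbut-2-enyl)chromen-4-one | O=c1ccoc2c1cc(CC=C(C)C)c(O[Si](C)(C)C(C)(C)C)c2CC=C(C)C
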